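(The readings stem from a simulated flask with made-up constants, and the scatter is random.)

**The vessel.** A stirred vessel of constant volume takes E and L, and I count both as fractions of the E charged.

| setting | ochre | teal | violet | theta | beta | delta |
|---|---|---|---|---|---|---|
| E | 0.050 M | 0.050 M | 0.050 M | 0.050 M | 0.050 M (fed, over 80 s) | 0.050 M |
| L | 0.065 M | 0.033 M | 0.13 M | 0.0650 M | 0.0650 M | 0.0650 M (fed, over 80 s) |
| remark | run made earlier | run made earlier | run made earlier | everything together at the start | all else is in the flask from the start; the feed brings no volume worth counting | all else is in the flask from the start; the feed brings no volume worth counting |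
| time |  |  |  | 2.0 min | 2.0 min | 2.0 min |

- ochre (time / s: D / %): 10.0: 22; 12.0: 24; 30.0: 31; 80.0: 35
- teal (time / s: D / %): 12.0: 16; 30.0: 15; 60.0: 19; 90.0: 16
- violet (time / s: D / %): 10.0: 35; 20.0: 51; 40.0: 58; 90.0: 58

(readings scatter by 2 percentage points)

1. the best flask by amount of D, in percent of the E charged; "all alike" if 1.5 percentage points covers them all (theta / beta / delta / all alike)
2. amount of D at the end, in percent of the E charged, theta
3. amount of D at the end, in percent of the E charged, beta
4. amount of D at the end, in percent of the E charged, delta

**Two exits.** In ochre, L goes in at 1.30 of the E charge, yet D levels off at 35%. So I take L to have a second exit, a first-order one that needs no E. L then meets E at a rate proportional to e, the fraction of E standing, and leaves by itself at a fixed rate.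

The tie level, the value of e at which these two rates are equal, is what I carry: 2.21, read from ochre. L reaches E with the share e/(e+tie), a selectivity. Summed over a run, this gives charge of L minus y = tie·ln(1/(1−y)), where y is the plateau of D. Violet reads 2.33 and teal 2.87, each with the 2 percentage points scatter of its readings.

**My reckoning.** Theta repeats ochre, so I expect about 35%. In my picture the share in delta depends on e and not on the L standing, so I let fed L walk much the same path. The life of L, read from violet's approach to its plateau, is 10.8 s. Delta's feed leaves 40.0 s after it ends, longer than that life. So I put delta near theta. In beta, one life of L admits e = 0.135, and with that e held in the share I reckon D at 7.51%.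

**The forecast.** It names theta, with 34.5% (32% to 37%) for theta, 9.5% (6% to 15%) for beta and 34% (30% to 37%) for delta. Its ground for beta is that “Feeding E lets L die before E arrives”. Its beta stands above mine.

**The flasks.** Theta gives 32.7%, beta 5.38% and delta 29.3%, so the best is theta.

    Z ⇌ D, rate k1*(cs1 - [D]) while solid is left; crystals form when [D] > cs1 (solubility = 3.40 mM, k = 10.3 /s)
    L → G (k = 0.160 /s)
    E + J → X (k = 2.85 /M/s)
    E + L → J (k = 2.96 /M/s)
    J → D (k = 0.144 /s)

**Beta's race.** At 0.0677 min in beta, L has a half-life of 2.0 min by its step with E but 0.0722 min by its loss to G, shorter by a factor of 27.1. At 1.00 min beta holds L at 0% of its charge and D at 5.38%, below the 7.51% that the tie level of 2.21 gave. For the neighbour of beta with 0.26 M of L, the same share gives 30.0%, and that flask gives 13.7%.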